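**Retrosynthetic overview**
1. Target 11 ⇐ acid unmasking of the cis-fused acetonide and silyl ether in 10.
2. 10 ⇐ ring–side-chain bond (target C6–C1′) made by a visible-light copper/photoredox decarboxylative alkylation of silyl dienol ether 7 with the N-hydroxyphthalimide ester 9 of erucic acid (C22 acid minus CO2 = the C21 chain).
3. 7 ⇐ hydroxy-enone 6 ⇐ Luche mono-reduction of the C2-symmetric ene-dione 5 (sets target C4–OH).
4. 5 ⇐ oxidation of cyclohexenediol 4 ⇐ ring-closing metathesis of diene-diol 3 (the carbocycle is the only ring formed; the dioxolane is bought).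
5. 3 ⇐ one-pot reduction–vinylation of dimethyl 2,3-O-isopropylidene-D-tartrate 1, the source of all chirality.

Assumption: 1, erucic acid 8 and all reagents are bought; intermediates use 1,3-benzodioxole numbering (C3a = target C6, C7a = target C5, C7 = target C4, C4 = target C1).

**Route**

Step 1
Reactants: 1 dimethyl (4S,5S)-2,2-dimethyl-1,3-dioxolane-4,5-dicarboxylate
Product: 3 (4R,5R)-4,5-bis(1-hydroxyprop-2-en-1-yl)-2,2-dimethyl-1,3-dioxolane (carbinol epimers), via tartraldehyde acetonide 2 (not isolated)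
Conditions: i-Bu2AlH (2.1 equiv), toluene, −78 °C, 2 h; then CH2=CHMgBr (4 equiv), THF, −78 → 0 °C; aq. KNaC4H4O6
Reagents that add atoms: vinylmagnesium bromide, C=C[Mg]Br
Why: One-pot half-reduction of both esters to aluminium hemiacetals and in situ Grignard addition (reduction–vinylation) avoids isolating the labile dialdehyde; the two new carbinol centres form as a mixture that is erased in step 3, and the tartrate centres are untouched.

Step 2
Reactants: 3 (4R,5R)-4,5-bis(1-hydroxyprop-2-en-1-yl)-2,2-dimethyl-1,3-dioxolane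
Product: 4 (3aR,7aR)-2,2-dimethyl-3a,4,7,7a-tetrahydro-1,3-benzodioxole-4,7-diol (C4/C7 epimers)
Conditions: RuCl2(=CHPh)(PCy3)(H2IMes) (second-generation Grubbs catalyst, 5 mol %), CH2Cl2 (0.01 M), 40 °C
Reagents that add atoms: none
Why: Ring-closing olefin metathesis of the 1,7-diene, helped by the free allylic hydroxyls, closes the cyclohexene with loss of ethylene and touches no stereocentre.

Step 3
Reactants: 4 (3aR,7aR)-2,2-dimethyl-3a,4,7,7a-tetrahydro-1,3-benzodioxole-4,7-diol
Product: 5 (3aS,7aS)-2,2-dimethyl-3a,7a-dihydro-1,3-benzodioxole-4,7-dione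
Conditions: Dess–Martin periodinane (2.5 equiv), CH2Cl2, 0 → 23 °C, 1 h; non-aqueous filtration through Celite/silica, used at once
Reagents that add atoms: none
Why: Dess–Martin oxidation of both allylic alcohols converges every carbinol epimer on one C2-symmetric ene-dione, so the stereochemical outcome of step 1 is irrelevant.

Step 4
Reactants: 5 (3aS,7aS)-2,2-dimethyl-3a,7a-dihydro-1,3-benzodioxole-4,7-dione
Product: 6 (3aS,7S,7aR)-7-hydroxy-2,2-dimethyl-7,7a-dihydro-1,3-benzodioxol-4(3aH)-one
Conditions: NaBH4 (0.5 equiv, portionwise), CeCl3·7H2O (1.1 equiv), MeOH, −78 °C; acetone quench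
Reagents that add atoms: none
Why: Luche 1,2-reduction of one of two homotopic carbonyls (only one constitution can form); axial hydride attack anti to the axial H-7a of the rigid trans-fused bicycle gives the equatorial 7-OH trans to O-7a, so target C4 is set by the tartrate-derived centre.

Step 5
Reactants: 6 (3aS,7S,7aR)-7-hydroxy-2,2-dimethyl-7,7a-dihydro-1,3-benzodioxol-4(3aH)-one
Product: 7 (7S,7aR)-2,2-dimethyl-4,7-bis(triethylsilyloxy)-7,7a-dihydro-1,3-benzodioxole
Conditions: Et3SiOTf (2.5 equiv), Et3N (4 equiv), CH2Cl2, −78 → 0 °C; filtration through Et3N-deactivated silica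
Reagents that add atoms: triethylsilyl trifluoromethanesulfonate, CC[Si](CC)(CC)OS(=O)(=O)C(F)(F)F
Why: Soft enolisation removes the only alpha′ hydrogen (axial H-3a, aligned with the carbonyl) to give the cross-conjugated 2-silyloxy diene and silylates the alcohol in the same pot; C3a becomes planar and is re-set in step 7.

Step 6
Reactants: 8 erucic acid, (13Z)-docos-13-enoic acid
Product: 9 1,3-dioxoisoindolin-2-yl (13Z)-docos-13-enoate
Conditions: N-hydroxyphthalimide (1.1 equiv), i-PrN=C=N-i-Pr (1.1 equiv), DMAP (5 mol %), CH2Cl2, 23 °C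
Reagents that add atoms: N-hydroxyphthalimide, O=C1c2ccccc2C(=O)N1O
Why: Steglich-type carbodiimide esterification gives the redox-active ester without touching the Z alkene.

Step 7
Reactants: 7 (7S,7aR)-2,2-dimethyl-4,7-bis(triethylsilyloxy)-7,7a-dihydro-1,3-benzodioxole; 9 1,3-dioxoisoindolin-2-yl (13Z)-docos-13-enoate (1.5 equiv)
Product: 10 (3aR,7S,7aR)-3a-[(12Z)-henicos-12-en-1-yl]-2,2-dimethyl-7-(triethylsilyloxy)-7,7a-dihydro-1,3-benzodioxol-4(3aH)-one
Conditions: Cu(MeCN)4PF6 (20 mol %), 4,7-diphenyl-1,10-phenanthroline (24 mol %), Ru(bpy)3(PF6)2 (2 mol %), CsF (1.5 equiv), degassed DMA/THF 1:1, 450 nm LEDs, 0 °C, 16 h; then H2O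
Reagents that add atoms: none
Why: Proposed new method: fluoride moves the dienolate from silicon to phenanthroline-ligated monovalent copper; excited Ru(bpy)3(PF6)2 is quenched by this electron-rich copper enolate to give the divalent copper enolate and a reduced ruthenium complex that reduces 9 to the primary henicosenyl radical with loss of CO2 and phthalimide anion; the radical is captured at copper and the trivalent alkyl copper enolate reductively eliminates through C3a, the only nucleophilic carbon of the cross-conjugated dienolate, on the face of H-7a so that the cis-fused dioxolane forms and the quaternary centre is set by C7a; the closest known reactions are the light-driven copper-catalysed decarboxylative C–N coupling of N-hydroxyphthalimide esters and the photoredox alkylation of aryl ketone silyl enol ethers with such esters, neither shown for a tetrasubstituted alpha-alkoxy dienol ether or for an oxygenated quaternary centre.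

Step 8
Reactants: 10 (3aR,7S,7aR)-3a-[(12Z)-henicos-12-en-1-yl]-2,2-dimethyl-7-(triethylsilyloxy)-7,7a-dihydro-1,3-benzodioxol-4(3aH)-one
Product: 11 (4S,5R,6R)-4,5,6-trihydroxy-6-[(12Z)-henicos-12-en-1-yl]cyclohex-2-en-1-one
Conditions: TFA/H2O/THF (2:1:2), 0 → 23 °C
Reagents that add atoms: none
Why: Aqueous acid hydrolyses the cis-fused acetonide and the triethylsilyl ether; the ketone cannot enolise toward the quaternary C6, so no dehydration or epimerisation follows.

**Compound list**
1 | dimethyl (4S,5S)-2,2-dimethyl-1,3-dioxolane-4,5-dicarboxylate (dimethyl 2,3-O-isopropylidene-D-tartrate) | COC(=O)[C@H]1OC(C)(C)O[C@@H]1C(=O)OC | starting material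
2 | (4S,5S)-2,2-dimethyl-1,3-dioxolane-4,5-dicarbaldehyde (tartraldehyde acetonide, held as its aluminium hemiacetal) | O=C[C@H]1OC(C)(C)O[C@@H]1C=O | intermediate
3 | (4R,5R)-4,5-bis(1-hydroxyprop-2-en-1-yl)-2,2-dimethyl-1,3-dioxolane (carbinol centres unassigned, mixture) | C=CC(O)[C@H]1OC(C)(C)O[C@@H]1C(O)C=C | intermediate
4 | (3aR,7aR)-2,2-dimethyl-3a,4,7,7a-tetrahydro-1,3-benzodioxole-4,7-diol (C4/C7 unassigned, mixture) | CC1(C)O[C@@H]2C(O)C=CC(O)[C@H]2O1 | intermediate
5 | (3aS,7aS)-2,2-dimethyl-3a,7a-dihydro-1,3-benzodioxole-4,7-dione | CC1(C)O[C@@H]2C(=O)C=CC(=O)[C@H]2O1 | intermediate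
6 | (3aS,7S,7aR)-7-hydroxy-2,2-dimethyl-7,7a-dihydro-1,3-benzodioxol-4(3aH)-one | CC1(C)O[C@@H]2C(=O)C=C[C@H](O)[C@H]2O1 | intermediate
7 | (7S,7aR)-2,2-dimethyl-4,7-bis(triethylsilyloxy)-7,7a-dihydro-1,3-benzodioxole | CC1(C)OC2=C(O[Si](CC)(CC)CC)C=C[C@H](O[Si](CC)(CC)CC)[C@H]2O1 | intermediate
8 | erucic acid, (13Z)-docos-13-enoic acid | CCCCCCCC/C=C\CCCCCCCCCCCC(=O)O | starting material
9 | 1,3-dioxoisoindolin-2-yl (13Z)-docos-13-enoate | CCCCCCCC/C=C\CCCCCCCCCCCC(=O)ON1C(=O)c2ccccc2C1=O | intermediate
10 | (3aR,7S,7aR)-3a-[(12Z)-henicos-12-en-1-yl]-2,2-dimethyl-7-(triethylsilyloxy)-7,7a-dihydro-1,3-benzodioxol-4(3aH)-one | CCCCCCCC/C=C\CCCCCCCCCCC[C@]1(OC(C)(C)O2)C(=O)C=C[C@H](O[Si](CC)(CC)CC)[C@H]12 | intermediate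
11 | (4S,5R,6R)-4,5,6-trihydroxy-6-[(12Z)-henicos-12-en-1-yl]cyclohex-2-en-1-one | CCCCCCCC/C=C\CCCCCCCCCCC[C@]1(O)C(=O)C=C[C@H](O)[C@H]1O | target

**Step count and risks**
Total steps: 8. Longest linear sequence: 7 (steps 1–5, 7, 8).

Step 7 (the new copper/photoredox alkylation). Risks are C–N coupling to the N-alkylphthalimide, radical addition at the diene terminus C6, and acylation of free enolate by 9. The fallback uses known enolate chemistry, sets out from 7 and returns at 10. Erucic acid 8 is chlorodecarboxylated (Pb(OAc)4, LiCl, benzene, 80 °C) to (12Z)-1-chlorohenicos-12-ene F1, which is exchanged with NaI in acetone to (12Z)-1-iodohenicos-12-ene F2. Compound 7 is cleaved with MeLi in THF at −40 °C to lithium (7S,7aR)-2,2-dimethyl-7-(triethylsilyloxy)-7,7a-dihydro-1,3-benzodioxol-4-olate F3. F3 is C-alkylated by F2 in THF/DMPU (−78 → −30 °C) on the H-7a face, giving 10.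

Step 3 (ene-dione 5). Both ring-fusion hydrogens are alpha to a carbonyl, so 5 can epimerise to the meso cis-fused dione (loss of optical purity) or tautomerise to the aromatic hydroquinone. The fallback sets out from 4 and returns at 6 without making 5. MnO2 (CH2Cl2, 23 °C) oxidises only one allylic alcohol of each diastereomer of 4, because the second is deactivated once the enone exists. This gives 6 together with its C7 epimer (3aS,7R,7aR)-7-hydroxy-2,2-dimethyl-7,7a-dihydro-1,3-benzodioxol-4(3aH)-one F4. After separation, F4 is inverted by a Mitsunobu reaction (PPh3, DIAD, HCO2H) to (3aS,7S,7aR)-2,2-dimethyl-4-oxo-3a,4,7,7a-tetrahydro-1,3-benzodioxol-7-yl formate F5, and mild methanolysis (KHCO3, MeOH, 0 °C) gives 6.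

Step 4 (mono-reduction). The risk is over-reduction or incomplete conversion, since the product enone is also reduced under Luche conditions. The fallback sets out from 5 and returns at 6. Both carbonyls are reduced (NaBH4 1.2 equiv, CeCl3·7H2O, MeOH, −78 °C) to the C2-symmetric all-trans diol (3aR,4S,7S,7aR)-2,2-dimethyl-3a,4,7,7a-tetrahydro-1,3-benzodioxole-4,7-diol F6. F6 is then desymmetrised by mono-oxidation with MnO2 in CH2Cl2, which stops at 6 because the two hydroxyls are homotopic and the remaining one is deactivated.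

**Further compounds**
F1 | step 7 | (12Z)-1-chlorohenicos-12-ene | CCCCCCCC/C=C\CCCCCCCCCCCCl
F2 | step 7 | (12Z)-1-iodohenicos-12-ene | CCCCCCCC/C=C\CCCCCCCCCCCI
F3 | step 7 | lithium (7S,7aR)-2,2-dimethyl-7-(triethylsilyloxy)-7,7a-dihydro-1,3-benzodioxol-4-olate | CC1(C)OC2=C(O[Li])C=C[C@H](O[Si](CC)(CC)CC)[C@H]2O1
F4 | step 3 | (3aS,7R,7aR)-7-hydroxy-2,2-dimethyl-7,7a-dihydro-1,3-benzodioxol-4(3aH)-one | CC1(C)O[C@@H]2C(=O)C=C[C@@H](O)[C@H]2O1
F5 | step 3 | (3aS,7S,7aR)-2,2-dimethyl-4-oxo-3a,4,7,7a-tetrahydro-1,3-benzodioxol-7-yl formate | CC1(C)O[C@@H]2C(=O)C=C[C@H](OC=O)[C@H]2O1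
F6 | step 4 | (3aR,4S,7S,7aR)-2,2-dimethyl-3a,4,7,7a-tetrahydro-1,3-benzodioxole-4,7-diol | CC1(C)O[C@@H]2[C@@H](O)C=C[C@H](O)[C@H]2O1
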